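**Plan**

1. Retrosynthetic cuts, in order: (i) the three O–CH3 bonds; (ii) the ArCH2–CH2 bond between the benzylic carbon of ring B (the dihydroxylated ring; this CH2 sits on the ring carbon ortho to the diaryl-ether oxygen) and C13 of the chain, traced back to a CH2–NH–CH2 unit in a 21-membered azacycle; (iii) the bond from that nitrogen to the benzylic carbon (imine from a ring-B aldehyde and a C13 azide); (iv) the diaryl ether C–O bond on ring B; (v) C1=C2 of the chain beside ring A (the monohydroxylated ring).
2. Forward: a ring-A aldehyde and a C12 ylide give the C13 chain (Wittig, hydrogenation); Ullmann coupling joins ring B; the chain end becomes an azide; Staudinger/aza-Wittig closes a 21-membered aza-ring, which is reduced to the secondary amine; nitrogen deletion contracts it to the 20-membered ring of the target; demethylation ends the route.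
3. Enabling feature: the benzylic carbon on ring B. As CHO it activates the neighbouring C–Br for ether formation and anchors the imine macrocyclisation; as ArCH2–N it supplies the stabilised benzylic radical on which N2 extrusion from a 1,1-diazene depends, so one nitrogen atom can serve as a temporary ring member and be excised.
4. Stereochemistry: the target has no stereocentre and no stereogenic double bond; the Wittig alkene geometry is erased by hydrogenation.

Key step: step 7

Remark on the chemistry: 3-hydroxy-5-methoxybenzaldehyde and 2-bromo-3,5-dimethoxybenzaldehyde are taken as purchasable; ring sizes are counted along the shorter arc through both benzene rings (20 atoms in the target, 21 in the nitrogen-containing precursor).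

**Route**

Step 1
Reactants: 1 12-bromododecan-1-ol
Product: 2 (12-hydroxydodecyl)triphenylphosphonium bromide
Conditions: PPh3 (1.1 equiv), MeCN, reflux
Reagents that add atoms: triphenylphosphine, c1ccc(cc1)P(c1ccccc1)c1ccccc1
Why: SN2 quaternisation of triphenylphosphine by the unhindered primary bromide (phosphonium salt formation) should proceed cleanly, the free hydroxyl being inert to the neutral phosphine.

Step 2
Reactants: 2 (12-hydroxydodecyl)triphenylphosphonium bromide; 3 3-hydroxy-5-methoxybenzaldehyde
Product: 5 (Z)-3-(13-hydroxytridec-1-en-1-yl)-5-methoxyphenol, via alkoxide ylide 4 (not isolated)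
Conditions: 2 (1.5 equiv), NaHMDS (4 equiv), THF, 0 °C; then 3, 0 °C → rt; aq NH4Cl
Reagents that add atoms: none
Why: Wittig olefination with a non-stabilised ylide should tolerate the alkoxide and the phenoxide because the phenoxide of 3 is meta to the formyl group and does not deactivate it by conjugation; the Z isomer is expected to predominate, and either geometry serves since the double bond is hydrogenated in step 3.

Step 3
Reactants: 5 (Z)-3-(13-hydroxytridec-1-en-1-yl)-5-methoxyphenol
Product: 6 3-(13-hydroxytridecyl)-5-methoxyphenol
Conditions: H2 (1 atm), 10% Pd/C, EtOAc/EtOH, rt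
Reagents that add atoms: none
Why: Heterogeneous catalytic hydrogenation should saturate the styrenyl double bond while the arene, the aryl ether, the phenol and the primary alcohol (no benzylic C–O bond is present) stay untouched.

Step 4
Reactants: 6 3-(13-hydroxytridecyl)-5-methoxyphenol; 7 2-bromo-3,5-dimethoxybenzaldehyde
Product: 8 2-[3-(13-hydroxytridecyl)-5-methoxyphenoxy]-3,5-dimethoxybenzaldehyde
Conditions: CuI (10 mol%), N,N-dimethylglycine·HCl (30 mol%), Cs2CO3 (2 equiv), dioxane, 100 °C
Reagents that add atoms: none
Why: Copper-catalysed Ullmann diaryl ether coupling should succeed because the ortho-formyl group activates the C–Br bond toward copper and the unhindered phenoxide of 6 is formed and arylated in preference to the far less acidic primary alcohol.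

Step 5
Reactants: 8 2-[3-(13-hydroxytridecyl)-5-methoxyphenoxy]-3,5-dimethoxybenzaldehyde
Product: 10 2-[3-(13-azidotridecyl)-5-methoxyphenoxy]-3,5-dimethoxybenzaldehyde, via mesylate 9 (not isolated)
Conditions: MsCl, Et3N, CH2Cl2, 0 °C; evaporate; NaN3, DMF, 60 °C
Reagents that add atoms: sodium azide, [Na+].[N-]=[N+]=[N-]
Why: Sulfonylation followed by SN2 displacement with azide at an unhindered primary carbon is reliable, and the non-enolisable aryl aldehyde is inert to both reagents.

Step 6
Reactants: 10 2-[3-(13-azidotridecyl)-5-methoxyphenoxy]-3,5-dimethoxybenzaldehyde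
Product: 13 21-membered macrocyclic secondary amine (ring B–CH2–NH–(CH2)13–ring A; tri-O-methyl), via iminophosphorane 11 (not isolated), via cyclic imine 12 (not isolated)
Conditions: 10 added by syringe pump to PPh3 (5 equiv), toluene, 80 °C (final ≤ 2 mM); cool; NaBH4, MeOH, 0 °C
Reagents that add atoms: none
Why: The Staudinger reaction turns the azide into an iminophosphorane that should condense with the aryl aldehyde of the same molecule (intramolecular aza-Wittig) under pseudo-high dilution to a strain-free 21-membered aldimine, which borohydride reduces to the amine; no other electrophile is present in 10.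

Step 7
Reactants: 13 21-membered macrocyclic secondary amine
Product: 16 tri-O-methyl ether of the target (20-membered ring; ring B–(CH2)14–ring A), via hydrazide adduct 14 (not isolated), via isodiazene 15 (not isolated)
Conditions: N-(benzyloxy)-N-(pivaloyloxy)-4-(trifluoromethyl)benzamide (1.5 equiv), THF (0.1 M), 45 °C, Ar
Reagents that add atoms: none
Why: The N–H of 13 displaces pivalate from the anomeric amide nitrogen (SN2 at N) to give 14, which collapses by a HERON-type shift of the benzyloxy group to the acyl carbon, releasing benzyl 4-(trifluoromethyl)benzoate and the 1,1-diazene 15. Homolysis of the benzylic C–N bond of 15 and loss of N2 leave a ring-B benzyl radical and the primary C13 radical in one solvent cage, and their recombination forms the ArCH2–CH2 bond. The closest known reaction type is anomeric-amide nitrogen deletion of secondary benzylic amines, including the ring contraction of cyclic benzylic amines such as tetrahydroisoquinolines. The 20-membered ring is closed by contraction of the 21-membered azacycle through geminate radical–radical recombination, a closure whose partners are born one N2 molecule apart, so it needs no high dilution and is not governed by exo/endo rules. No stereocentre is formed. The step needs chemoselective amination at the single N–H (secured by carrying all three phenols as methyl ethers, which like the arenes are inert to the reagent) and recombination in preference to disproportionation, tetrazene formation or cage escape (secured by the tether and by the electron-rich, ortho-aryloxy-substituted benzylic position of ring B, which weakens the C–N bond of 15 and stabilises the radical).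

Step 8
Reactants: 16 tri-O-methyl ether of the target
Product: 18 CNP0173380.0 (target), via tris(dibromoboryl) ether 17 (not isolated)
Conditions: BBr3 (6 equiv), CH2Cl2, −78 °C → rt; H2O, 0 °C
Reagents that add atoms: none
Why: Boron tribromide cleaves aryl methyl ethers by Lewis-acid activation and SN2 attack of bromide on the methyl carbon, whereas the diaryl ether has no sp3 carbon on oxygen and should survive, so hydrolysis of the aryl borates gives the triphenol.

**Compound list**

1 | 12-bromododecan-1-ol | OCCCCCCCCCCCCBr | starting material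
2 | (12-hydroxydodecyl)triphenylphosphonium bromide | OCCCCCCCCCCCC[P+](c1ccccc1)(c1ccccc1)c1ccccc1.[Br-] | intermediate
3 | 3-hydroxy-5-methoxybenzaldehyde | O=Cc1cc(O)cc(OC)c1 | starting material
4 | sodium 12-(triphenyl-λ5-phosphanylidene)dodecan-1-olate (alkoxide ylide) | [Na+].[O-]CCCCCCCCCCCC=P(c1ccccc1)(c1ccccc1)c1ccccc1 | intermediate (not isolated)
5 | (Z)-3-(13-hydroxytridec-1-en-1-yl)-5-methoxyphenol (E isomer converges) | OCCCCCCCCCCC/C=C\c1cc(O)cc(OC)c1 | intermediate
6 | 3-(13-hydroxytridecyl)-5-methoxyphenol | OCCCCCCCCCCCCCc1cc(O)cc(OC)c1 | intermediate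
7 | 2-bromo-3,5-dimethoxybenzaldehyde | O=Cc1cc(OC)cc(OC)c1Br | starting material
8 | 2-[3-(13-hydroxytridecyl)-5-methoxyphenoxy]-3,5-dimethoxybenzaldehyde | O=Cc1cc(OC)cc(OC)c1Oc1cc(OC)cc(CCCCCCCCCCCCCO)c1 | intermediate
9 | 13-[3-(2-formyl-4,6-dimethoxyphenoxy)-5-methoxyphenyl]tridecyl methanesulfonate | O=Cc1cc(OC)cc(OC)c1Oc1cc(OC)cc(CCCCCCCCCCCCCOS(C)(=O)=O)c1 | intermediate (not isolated)
10 | 2-[3-(13-azidotridecyl)-5-methoxyphenoxy]-3,5-dimethoxybenzaldehyde | O=Cc1cc(OC)cc(OC)c1Oc1cc(OC)cc(CCCCCCCCCCCCCN=[N+]=[N-])c1 | intermediate
11 | 3,5-dimethoxy-2-[3-methoxy-5-[13-[(triphenyl-λ5-phosphanylidene)amino]tridecyl]phenoxy]benzaldehyde (iminophosphorane) | O=Cc1cc(OC)cc(OC)c1Oc1cc(OC)cc(CCCCCCCCCCCCCN=P(c2ccccc2)(c2ccccc2)c2ccccc2)c1 | intermediate (not isolated)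
12 | 21-membered macrocyclic (E)-aldimine, ring B–CH=N–(CH2)13–ring A, tri-O-methyl | COc1cc2cc(c1)Oc1c(OC)cc(OC)cc1/C=N/CCCCCCCCCCCCC2 | intermediate (not isolated)
13 | 21-membered macrocyclic secondary amine, ring B–CH2–NH–(CH2)13–ring A, tri-O-methyl | COc1cc2cc(c1)Oc1c(OC)cc(OC)cc1CNCCCCCCCCCCCCC2 | intermediate
14 | hydrazide adduct: N-(benzyloxy)-4-(trifluoromethyl)benzamide bonded through its nitrogen to the ring nitrogen of 13 | COc1cc2cc(c1)Oc1c(OC)cc(OC)cc1CN(CCCCCCCCCCCCC2)N(OCc1ccccc1)C(=O)c1ccc(cc1)C(F)(F)F | intermediate (not isolated)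
15 | macrocyclic 1,1-diazene (isodiazene) derived from 13 | COc1cc2cc(c1)Oc1c(OC)cc(OC)cc1C[N+](=[N-])CCCCCCCCCCCCC2 | intermediate (not isolated)
16 | tri-O-methyl ether of the target, 20-membered ring, ring B–(CH2)14–ring A | COc1cc2cc(c1)Oc1c(OC)cc(OC)cc1CCCCCCCCCCCCCC2 | intermediate
17 | tris(dibromoboryl) ether of the target | BrB(Br)Oc1cc2cc(c1)Oc1c(OB(Br)Br)cc(OB(Br)Br)cc1CCCCCCCCCCCCCC2 | intermediate (not isolated)
18 | CNP0173380.0: 3-hydroxy-5-alkylphenyl 2,4-dihydroxy-6-alkylphenyl ether in which the two alkyl groups are the ends of one (CH2)14 chain | Oc1cc2cc(c1)Oc1c(O)cc(O)cc1CCCCCCCCCCCCCC2 | target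

**Summary**

Total step count: 8. Longest linear sequence: 8 steps (1 → 18).

Steps most likely to fail:

1. Step 7 (nitrogen deletion). After amination the 1,1-diazene may be diverted (tautomerisation to a hydrazone, dimerisation to a tetrazene), or the tethered radical pair may disproportionate or escape the cage instead of recombining, so the ring opens instead of contracting. The fallback uses sulfur instead of nitrogen as the temporary ring atom and an ionic extrusion instead of a radical pair; it sets out from 8 and comes back at 16. Reduction of 8 (NaBH4, MeOH, 0 °C) should give the diol F1. Double Appel bromination (CBr4, PPh3, CH2Cl2, 0 °C) should give the benzylic/primary dibromide F2. Na2S·9H2O under high dilution (EtOH/THF, 50 °C, syringe pump) should close the 21-membered cyclic sulfide F3. mCPBA (2.2 equiv, CH2Cl2, 0 °C) should give the sulfone F4. Ramberg–Bäcklund ring contraction (CF2Br2, KOH on Al2O3, t-BuOH/CH2Cl2, 0 °C → rt) should give the macrocyclic styrene F5, of which both alkene isomers serve. Hydrogenation (H2, Pd/C, EtOAc) then leads to 16.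

2. Step 6 (aza-Wittig macrocyclisation). Condensation between different molecules may outrun ring closure and give oligomeric imines, or the iminophosphorane may be hydrolysed before it meets the aldehyde. The fallback closes the same ring by irreversible N-alkylation instead of carbonyl condensation; it sets out from 10 and comes back at 13. NaBH4 (MeOH, 0 °C) should reduce the aldehyde of 10 to the azido benzylic alcohol F6. Staudinger reduction (PPh3, THF/H2O, 50 °C) should give the amino alcohol F7. 2-Nitrobenzenesulfonyl chloride/Et3N (CH2Cl2, 0 °C) should sulfonylate nitrogen selectively to the sulfonamide F8. Mitsunobu N-alkylation under high dilution (PPh3, DIAD, toluene/THF; Fukuyama–Mitsunobu reaction) should give the N-nosyl macrocycle F9. PhSH/K2CO3 (DMF, rt) removes the nosyl group and gives 13.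

3. Step 4 (Ullmann coupling). Copper insertion and C–O bond formation at a bromide flanked by CHO and OMe may be slow, so that protodebromination of 7 and degradation of the aldehyde take over. The fallback replaces copper catalysis by uncatalysed addition–elimination; it sets out from 6 and comes back at 8. Electrophilic fluorination of purchasable 3,5-dimethoxybenzaldehyde (Selectfluor, MeCN) should give 2-fluoro-3,5-dimethoxybenzaldehyde F10, whose small fluoride is activated by the ortho-formyl group. SNAr with the phenoxide of 6 (K2CO3, DMAc, 130 °C) should then give 8.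

**Further compounds**

F1 | step 7 | [2-[3-(13-hydroxytridecyl)-5-methoxyphenoxy]-3,5-dimethoxyphenyl]methanol (diol) | OCc1cc(OC)cc(OC)c1Oc1cc(OC)cc(CCCCCCCCCCCCCO)c1
F2 | step 7 | 1-(bromomethyl)-2-[3-(13-bromotridecyl)-5-methoxyphenoxy]-3,5-dimethoxybenzene (dibromide) | BrCc1cc(OC)cc(OC)c1Oc1cc(OC)cc(CCCCCCCCCCCCCBr)c1
F3 | step 7 | 21-membered cyclic sulfide, ring B–CH2–S–(CH2)13–ring A, tri-O-methyl | COc1cc2cc(c1)Oc1c(OC)cc(OC)cc1CSCCCCCCCCCCCCC2
F4 | step 7 | 21-membered cyclic sulfone, ring B–CH2–SO2–(CH2)13–ring A, tri-O-methyl | COc1cc2cc(c1)Oc1c(OC)cc(OC)cc1CS(=O)(=O)CCCCCCCCCCCCC2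
F5 | step 7 | 20-membered macrocyclic styrene, ring B–CH=CH–(CH2)12–ring A, tri-O-methyl (E shown) | COc1cc2cc(c1)Oc1c(OC)cc(OC)cc1/C=C/CCCCCCCCCCCC2
F6 | step 6 | [2-[3-(13-azidotridecyl)-5-methoxyphenoxy]-3,5-dimethoxyphenyl]methanol | OCc1cc(OC)cc(OC)c1Oc1cc(OC)cc(CCCCCCCCCCCCCN=[N+]=[N-])c1
F7 | step 6 | [2-[3-(13-aminotridecyl)-5-methoxyphenoxy]-3,5-dimethoxyphenyl]methanol | OCc1cc(OC)cc(OC)c1Oc1cc(OC)cc(CCCCCCCCCCCCCN)c1
F8 | step 6 | N-[13-[3-[2-(hydroxymethyl)-4,6-dimethoxyphenoxy]-5-methoxyphenyl]tridecyl]-2-nitrobenzenesulfonamide | OCc1cc(OC)cc(OC)c1Oc1cc(OC)cc(CCCCCCCCCCCCCNS(=O)(=O)c2ccccc2[N+](=O)[O-])c1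
F9 | step 6 | N-(2-nitrobenzenesulfonyl) derivative of macrocyclic amine 13 | COc1cc2cc(c1)Oc1c(OC)cc(OC)cc1CN(CCCCCCCCCCCCC2)S(=O)(=O)c1ccccc1[N+](=O)[O-]
F10 | step 4 | 2-fluoro-3,5-dimethoxybenzaldehyde | O=Cc1cc(OC)cc(OC)c1F
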